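Numbering follows the target's 1-oxaspiro[4.4]nonane skeleton: O1, C2, C3, C4, spiro C5, C6=O, C7=C8, C9. Ring A is the cyclopentenone C5–C9 and ring B is the tetrahydrofuran.
Retrosynthesis: C9 is a tertiary carbinol that carries an acetyl group and sits next to spiro C5, and this C(OH)–C(=O)CH3 unit is the retron of an α-ketol shift. The C5–C9 bond is cut first and C5 is rejoined to the acetyl carbon, which turns ring A into a six-membered 10-hydroxy-10-methylcyclohex-7-ene-6,9-dione. Then the two C–O bonds at C9/C10 are cut (back to a cyclohexa-2,4-dienone), then O1–C5 (back to a flat phenol), and last the aryl–CH2 bond.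
Forward: a chain iodide (three steps from natural phytol) is joined to metalated 2,3,5-trimethylphenol ether. Ring B closes on the arene by dearomatizing spiroetherification, the six-membered ring is ketohydroxylated, and it is contracted to ring A in the last step.
Stereochemistry: C4' and C8' are bought with phytol. C2 is S, opposite in space to C2 of natural (2R,4'R,8'R)-α-tocopherol, so that chromanol cannot be used; C2 comes from a Sharpless epoxidation. C5 comes from a chiral iodoarene catalyst, because the remote C2 (CH3 against CH2R) cannot bias the ring faces. The transient C10 and then C9 are relayed from C5 by substrate control.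

Key step: step 9

Assumption 1: natural (2E,7R,11R)-phytol is taken as the commercial form of phytol.
Assumption 2: the (R,R) antipode of the iodoarene catalyst is taken to give the 5R spiro centre. If the sense of induction is the reverse, the equally accessible (S,S) antipode is used and nothing else changes.

Step 1
Reactants: 1 (2E,7R,11R)-phytol
Product: 2 (2S,3S,7R,11R)-2,3-epoxyphytol
Conditions: Ti(OiPr)4 (10 mol %), L-(+)-diethyl tartrate (12 mol %), t-BuOOH, 4 Å MS, CH2Cl2, −20 °C
Reagents that add atoms: tert-butyl hydroperoxide, CC(C)(C)OO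
Why: In this Sharpless asymmetric epoxidation the titanium tartrate complex binds the allylic OH and, with the L-(+)-tartrate, should give the 2S,3S epoxide as with other E-3-methylalk-2-en-1-ols, which fixes the later C2 as S while the remote 7R and 11R centres play no part.

Step 2
Reactants: 2 (2S,3S,7R,11R)-2,3-epoxyphytol
Product: 3 (3S,7R,11R)-3,7,11,15-tetramethylhexadecane-1,3-diol
Conditions: LiAlH4, THF, 0 °C to rt; aqueous work-up
Reagents that add atoms: none
Why: In this reductive opening of a 2,3-epoxy alcohol the alkoxyaluminate delivers hydride to the less substituted C2, so the C3–O bond is untouched and the 3S tertiary carbinol is kept.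

Step 3
Reactants: 3 (3S,7R,11R)-3,7,11,15-tetramethylhexadecane-1,3-diol
Product: 4 (3S,7R,11R)-1-iodo-3,7,11,15-tetramethylhexadecan-3-ol
Conditions: I2, PPh3, imidazole, CH2Cl2, 0 °C
Reagents that add atoms: iodine, II
Why: The Appel-type iodination runs by SN2 displacement of an oxyphosphonium salt, so only the primary OH reacts and the tertiary carbinol stays unchanged.

Step 4
Reactants: 5 2,3,5-trimethylphenol
Product: 6 1-(methoxymethoxy)-2,3,5-trimethylbenzene
Conditions: MOMCl, iPr2NEt, CH2Cl2, 0 °C to rt
Reagents that add atoms: chloromethyl methyl ether, COCCl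
Why: O-Alkylation of the phenol gives the acetal ether, which masks the acidic OH and serves as the directing group for the next step.

Step 5
Reactants: 6 1-(methoxymethoxy)-2,3,5-trimethylbenzene; 4 (3S,7R,11R)-1-iodo-3,7,11,15-tetramethylhexadecan-3-ol
Product: 9 (3S,7R,11R)-1-[2-(methoxymethoxy)-3,4,6-trimethylphenyl]-3,7,11,15-tetramethylhexadecan-3-ol, via aryllithium 7 (not isolated), via arylmagnesium bromide 8 (not isolated)
Conditions: 6 (2.4 equiv), n-BuLi, TMEDA, Et2O, 0 °C to rt; MgBr2·OEt2, THF, 0 °C; then 4 (1 equiv), Li2CuCl4 (5 mol %), −20 °C to rt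
Reagents that add atoms: none
Why: Directed ortho-metalation takes the only ring C–H next to the OMOM group, and after transmetalation a copper-catalysed Grignard–alkyl iodide cross-coupling forms the aryl–CH2 bond, the first equivalent of 8 merely turning the tertiary OH into its inert magnesium alkoxide so that C3 is not touched.

Step 6
Reactants: 9 (3S,7R,11R)-1-[2-(methoxymethoxy)-3,4,6-trimethylphenyl]-3,7,11,15-tetramethylhexadecan-3-ol
Product: 10 2-[(3S,7R,11R)-3-hydroxy-3,7,11,15-tetramethylhexadecyl]-3,5,6-trimethylphenol
Conditions: HCl (cat.), MeOH, rt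
Reagents that add atoms: none
Why: Acid-catalysed acetal exchange with methanol removes the aryl MOM group under conditions too mild to ionise the non-benzylic tertiary carbinol, so neither chroman formation nor loss of the S centre is expected.

Step 7
Reactants: 10 2-[(3S,7R,11R)-3-hydroxy-3,7,11,15-tetramethylhexadecyl]-3,5,6-trimethylphenol
Product: 11 (2S,5R)-2,7,8,10-tetramethyl-2-[(4R,8R)-4,8,12-trimethyltridecyl]-1-oxaspiro[4.5]deca-7,9-dien-6-one
Conditions: (R,R)-2-iodoresorcinol bis[1-(2,4,6-trimethylbenzoylamino)propan-2-yl] ether (10 mol %), dried mCPBA (1.2 equiv), CH2Cl2–(CF3)2CHOH, −20 °C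
Reagents that add atoms: none
Why: Proposed new method: mCPBA turns the iodoarene into a chiral aryl-λ3-iodane (trivalent iodine) that exchanges a ligand for the phenol oxygen. The tethered tertiary OH then attacks the alkyl-bearing ortho carbon in a 5-exo spirocyclisation while the iodoarene leaves, so the face is chosen by the hydrogen-bonded amide arms held at the phenol oxygen and not by the remote C2. Only this ortho carbon has a tethered nucleophile, the free para C–H is flanked by two methyl groups, the medium holds no good external nucleophile, and the fully substituted product cannot rearomatise. The closest known reaction types are the oxidative ortho-spirolactonisation of phenols and naphthols and the cycloetherification of naphthol-tethered alcohols with the same catalyst class; what is new is a tertiary alcohol on a pentasubstituted phenol.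

Step 8
Reactants: 11 (2S,5R)-2,7,8,10-tetramethyl-2-[(4R,8R)-4,8,12-trimethyltridecyl]-1-oxaspiro[4.5]deca-7,9-dien-6-one
Product: 12 (2S,5R,10R)-10-hydroxy-2,7,8,10-tetramethyl-2-[(4R,8R)-4,8,12-trimethyltridecyl]-1-oxaspiro[4.5]dec-7-ene-6,9-dione
Conditions: RuCl3 (2 mol %), Oxone, NaHCO3, EtOAc–MeCN–H2O, rt
Reagents that add atoms: potassium peroxymonosulfate (active part of Oxone), [K+].[O-]S(=O)(=O)OO
Why: In this catalytic ketohydroxylation RuO4 made in situ adds [3+2] to C9=C10, the trisubstituted and more electron-rich γ,δ-bond of the dienone, rather than to the tetrasubstituted enone bond C7=C8, and peroxymonosulfate oxidises the ruthenate ester at its secondary carbon to the α-ketol, addition anti to the allylic C5–O1 bond (away from the oxygen lone pairs and the C2 methyl group) setting the transient C10 as R.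

Step 9
Reactants: 12 (2S,5R,10R)-10-hydroxy-2,7,8,10-tetramethyl-2-[(4R,8R)-4,8,12-trimethyltridecyl]-1-oxaspiro[4.5]dec-7-ene-6,9-dione
Product: 13 alpha-tocospiro A, (2S,5R,9S)-9-acetyl-9-hydroxy-2,7,8-trimethyl-2-[(4R,8R)-4,8,12-trimethyltridecyl]-1-oxaspiro[4.4]non-7-en-6-one
Conditions: Mg(OTf)2 (20 mol %), toluene–MeCN, 70 °C
Reagents that add atoms: none
Why: Mg(OTf)2 binds the C10 hydroxyl, the C9 carbonyl oxygen and the gauche O1 of 12 in a syn chelate, and as C10 puckers out of the enedione plane the C10–C5 σ bond aligns with π*(C9=O), so C5 shifts suprafacially from C10 to C9 with retention at C5 while C10 becomes the acetyl carbonyl (α-ketol or acyloin rearrangement). The closest known reaction type is the acyloin ring contraction of six-membered cyclic α-ketols, such as the hop α-acids to the five-membered iso-α-acids, which divalent magnesium accelerates. Ring A is not closed by an exo or endo attack but by this 1,2-carbon shift through a three-centre transition state, which turns six ring atoms into five. C9 is the only new stereocentre: in the chelate the equatorial C10–O bond lies syn to C9=O and C10 leaves toward the O1 face, so the acetyl group ends cis to O1 and the OH cis to C4H2 (9S); because the shift is reversible, this epimer, with the larger acetyl away from C4H2, should also be favoured at equilibrium, so the C10 configuration of 12 is not decisive. The step needs migration of ring carbon C5 rather than of the C10 methyl group, and no retro-aldol cleavage of C10–C5: C5 is fully substituted and oxygen-bearing (higher migratory aptitude), contraction takes one carbonyl out of the doubly acceptor-substituted enedione, and the base-free medium keeps slow the fragmentation that would scramble C5.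

Compound list
1 | (2E,7R,11R)-phytol | OC/C=C(\C)CCC[C@H](C)CCC[C@H](C)CCCC(C)C | starting material
2 | (2S,3S,7R,11R)-2,3-epoxyphytol, {(2S,3S)-3-methyl-3-[(4R,8R)-4,8,12-trimethyltridecyl]oxiran-2-yl}methanol | OC[C@@H]1O[C@@]1(C)CCC[C@H](C)CCC[C@H](C)CCCC(C)C | intermediate
3 | (3S,7R,11R)-3,7,11,15-tetramethylhexadecane-1,3-diol | OCC[C@@](C)(O)CCC[C@H](C)CCC[C@H](C)CCCC(C)C | intermediate
4 | (3S,7R,11R)-1-iodo-3,7,11,15-tetramethylhexadecan-3-ol | ICC[C@@](C)(O)CCC[C@H](C)CCC[C@H](C)CCCC(C)C | intermediate
5 | 2,3,5-trimethylphenol | Cc1cc(C)c(C)c(O)c1 | starting material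
6 | 1-(methoxymethoxy)-2,3,5-trimethylbenzene | COCOc1cc(C)cc(C)c1C | intermediate
7 | [2-(methoxymethoxy)-3,4,6-trimethylphenyl]lithium | [Li]c1c(C)cc(C)c(C)c1OCOC | intermediate
8 | [2-(methoxymethoxy)-3,4,6-trimethylphenyl]magnesium bromide | Br[Mg]c1c(C)cc(C)c(C)c1OCOC | intermediate
9 | (3S,7R,11R)-1-[2-(methoxymethoxy)-3,4,6-trimethylphenyl]-3,7,11,15-tetramethylhexadecan-3-ol | COCOc1c(C)c(C)cc(C)c1CC[C@@](C)(O)CCC[C@H](C)CCC[C@H](C)CCCC(C)C | intermediate
10 | 2-[(3S,7R,11R)-3-hydroxy-3,7,11,15-tetramethylhexadecyl]-3,5,6-trimethylphenol | Oc1c(C)c(C)cc(C)c1CC[C@@](C)(O)CCC[C@H](C)CCC[C@H](C)CCCC(C)C | intermediate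
11 | (2S,5R)-2,7,8,10-tetramethyl-2-[(4R,8R)-4,8,12-trimethyltridecyl]-1-oxaspiro[4.5]deca-7,9-dien-6-one | CC1=CC(C)=C(C)C(=O)[C@@]12CC[C@](C)(CCC[C@H](C)CCC[C@H](C)CCCC(C)C)O2 | intermediate
12 | (2S,5R,10R)-10-hydroxy-2,7,8,10-tetramethyl-2-[(4R,8R)-4,8,12-trimethyltridecyl]-1-oxaspiro[4.5]dec-7-ene-6,9-dione | C[C@]1(O)C(=O)C(C)=C(C)C(=O)[C@@]12CC[C@](C)(CCC[C@H](C)CCC[C@H](C)CCCC(C)C)O2 | intermediate
13 | alpha-tocospiro A, (2S,5R,9S)-9-acetyl-9-hydroxy-2,7,8-trimethyl-2-[(4R,8R)-4,8,12-trimethyltridecyl]-1-oxaspiro[4.4]non-7-en-6-one | CC(=O)[C@]1(O)C(C)=C(C)C(=O)[C@@]12CC[C@](C)(CCC[C@H](C)CCC[C@H](C)CCCC(C)C)O2 | target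

Total step count: 9. Longest linear sequence: 8 (steps 1, 2, 3, 5, 6, 7, 8, 9).

Steps most likely to fail

Step 7. An external oxygen nucleophile may attack the free para position, which leads to over-oxidation. The reaction may also run through a free phenoxenium ion, which would erode catalyst control over the ring face. The fallback gives up catalyst control and uses known chemistry. It sets out from 10, which is oxidised with stoichiometric PhI(OAc)2 in (CF3)2CHOH, an established dearomatizing spiroetherification. This should give 11 together with its C5 epimer, the (2S,5S)-spirodienone F1. The two diastereomers are separated by chromatography. F1 is returned to 10 by reductive rearomatisation (Zn, AcOH) and recycled. The fallback comes back to the route at 11.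

Step 9. The C10 methyl group may migrate instead of C5, retro-aldol opening of C10–C5 may erode the C5 configuration, or the chelate may turn over slowly. The fallback reaches the rearranging alkoxide from a different precursor. It sets out from 10. Teuber oxidation with (KSO3)2NO in buffered aqueous acetone gives the (3'S)-tocopherolquinone F2. Weitz–Scheffer epoxidation (t-BuOOH, DBU, CH2Cl2) then gives the side-chain-bearing epoxyquinone F3, after chromatographic removal of the ring-regioisomeric and facial isomers. Deprotonation of the tertiary OH with t-BuMgCl in THF should trigger a 5-exo-tet opening of the epoxide at the side-chain-bearing carbon with inversion. This releases the magnesium alkoxide of 12 in an aprotic medium, where it contracts in the same flask. The fallback comes back to the route at 13.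

Step 8. Over-oxidation may cleave the C9–C10 bond, and facial selectivity at C10 may be poor. The fallback separates addition from oxidation. It sets out from 11, which is dihydroxylated with K2OsO2(OH)4 (cat.) and NMO in acetone–water to the cis-9,10-diol F4. Only the secondary allylic OH of F4 is then oxidised (SO3·pyridine, DMSO, Et3N, or MnO2). The fallback comes back to the route at 12.

Further compounds
F1 | step 7 | (2S,5S)-2,7,8,10-tetramethyl-2-[(4R,8R)-4,8,12-trimethyltridecyl]-1-oxaspiro[4.5]deca-7,9-dien-6-one | CC1=CC(C)=C(C)C(=O)[C@]12CC[C@](C)(CCC[C@H](C)CCC[C@H](C)CCCC(C)C)O2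
F2 | step 9 | 2-[(3S,7R,11R)-3-hydroxy-3,7,11,15-tetramethylhexadecyl]-3,5,6-trimethylcyclohexa-2,5-diene-1,4-dione | CC1=C(C)C(=O)C(CC[C@@](C)(O)CCC[C@H](C)CCC[C@H](C)CCCC(C)C)=C(C)C1=O
F3 | step 9 | (1S,6R)-1-[(3S,7R,11R)-3-hydroxy-3,7,11,15-tetramethylhexadecyl]-3,4,6-trimethyl-7-oxabicyclo[4.1.0]hept-3-ene-2,5-dione | CC1=C(C)C(=O)[C@@]2(CC[C@@](C)(O)CCC[C@H](C)CCC[C@H](C)CCCC(C)C)O[C@@]2(C)C1=O
F4 | step 8 | (2S,5R,9S,10S)-9,10-dihydroxy-2,7,8,10-tetramethyl-2-[(4R,8R)-4,8,12-trimethyltridecyl]-1-oxaspiro[4.5]dec-7-en-6-one | C[C@]1(O)[C@@H](O)C(C)=C(C)C(=O)[C@@]12CC[C@](C)(CCC[C@H](C)CCC[C@H](C)CCCC(C)C)O2
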